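**Retrosynthetic overview**

- The target comes from its pentamethyl ether by global O-demethylation. Both benzene rings are bought with their oxygen pattern in place, so the pyran ring is the only ring that is built.
- The pyran ring is closed at O1–C8a by intramolecular SNAr of the C2 alkoxide on a C8a–F bond. This happens in the same flask directly after a B-alkyl Suzuki–Miyaura coupling has made C4–C4a, so two simple halves (a γ-hydroxy alkylboronate and a bromofluoro aryl ketone) become the full skeleton in one operation.
- Enabling feature: in ring A (the benzene ring of the chroman) C8a lies para to the C6 isovaleryl carbonyl and meta to both methoxy groups, so a C8a–F bond is activated for substitution. The 4-fluoro-2,6-dimethoxyphenyl ketone is symmetric about its C6···C8a axis, so the future C4a and C8 are equivalent, and O1 and C4 sit 1,3 on the C2–C3–C4 chain.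
- The γ-hydroxy boronate comes from a catalytic enantioselective, syn-selective allylboration of one formyl group of threefold-symmetric 2,4,6-trimethoxybenzene-1,3,5-tricarbaldehyde with the (Z)-1,4-bis-boronate of isoprene, then alkene hydrogenation. This sets C2 and C3 and leaves the other two formyl groups as the CHO groups of the target.
- The bromofluoro ketone comes from 4-fluoro-2,6-dimethoxybenzaldehyde by Grignard addition, oxidation and bromination.

Key step: step 7

Assumption (chemistry): the chiral phosphoric acid (R)-TRIP is taken to deliver the allyl group to the Re face of the aryl aldehyde, as it does with simple aryl aldehydes; if the sense were opposite, the (S)-catalyst would be used.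

**Step 1**
Reactants: 1 isoprene (2-methylbuta-1,3-diene); 2 bis(pinacolato)diboron
Product: 3 (Z)-2,2'-(2-methylbut-2-ene-1,4-diyl)bis(4,4,5,5-tetramethyl-1,3,2-dioxaborolane)
Conditions: Pt(PPh3)4 (3 mol %), toluene, 80 °C, sealed tube
Reagents that add atoms: none
Why: Zerovalent-platinum-catalysed 1,4-diboration of a 1,3-diene, in which the diene binds in its s-cis form and both boryl groups are delivered to its termini from one metal centre, should give only the Z 1,4-adduct; no stereocentre is formed.

**Step 2**
Reactants: 3 (Z)-2,2'-(2-methylbut-2-ene-1,4-diyl)bis(4,4,5,5-tetramethyl-1,3,2-dioxaborolane); 4 2,4,6-trimethoxybenzene-1,3,5-tricarbaldehyde (3 equiv, excess recovered)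
Product: 5 5-[(1R,2S)-1-hydroxy-3-methyl-2-[(4,4,5,5-tetramethyl-1,3,2-dioxaborolan-2-yl)methyl]but-3-en-1-yl]-2,4,6-trimethoxybenzene-1,3-dicarbaldehyde
Conditions: (R)-3,3'-bis(2,4,6-triisopropylphenyl)-1,1'-binaphthyl-2,2'-diyl hydrogen phosphate ((R)-TRIP, 5 mol %), 4 Å molecular sieves, toluene, −30 °C; then aq. NaHCO3 (cleaves the O–B bond)
Reagents that add atoms: none
Why: Chiral-phosphoric-acid-catalysed allylboration through a closed chair transition state, in which the 2-methylallyl boron terminus reacts at its CH γ-carbon (the other terminus would have to build a quaternary centre), the Z-placed CH2Bpin group is forced axial and gives the syn relation of O and CH2B that sets C3, the catalyst shields one face of the formyl group and sets C2 as R, and the excess of 4 together with the lower electrophilicity of the two remaining formyl groups should hold the reaction at one allyl transfer.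

**Step 3**
Reactants: 5 5-[(1R,2S)-1-hydroxy-3-methyl-2-[(4,4,5,5-tetramethyl-1,3,2-dioxaborolan-2-yl)methyl]but-3-en-1-yl]-2,4,6-trimethoxybenzene-1,3-dicarbaldehyde
Product: 6 5-[(1R,2S)-1-hydroxy-3-methyl-2-[(4,4,5,5-tetramethyl-1,3,2-dioxaborolan-2-yl)methyl]butyl]-2,4,6-trimethoxybenzene-1,3-dicarbaldehyde
Conditions: H2 (1 atm), RhCl(PPh3)3 (5 mol %), toluene–EtOH (1:1), rt
Reagents that add atoms: none
Why: Homogeneous hydrogenation with RhCl(PPh3)3 should reduce the unhindered 1,1-disubstituted alkene and leave the aryl aldehydes, the C–B bond and the benzylic C–O bond alone; no stereocentre is formed, and the allylic C3–H that could lead to a diene by β-hydride elimination in step 7 is removed.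

**Step 4**
Reactants: 7 4-fluoro-2,6-dimethoxybenzaldehyde; 8 isobutylmagnesium bromide
Product: 9 1-(4-fluoro-2,6-dimethoxyphenyl)-3-methylbutan-1-ol (racemic)
Conditions: THF, 0 °C to rt; then H2O
Reagents that add atoms: none
Why: Grignard addition to a non-enolisable aldehyde; the carbinol centre is formed racemic and is removed in step 5.

**Step 5**
Reactants: 9 1-(4-fluoro-2,6-dimethoxyphenyl)-3-methylbutan-1-ol
Product: 10 1-(4-fluoro-2,6-dimethoxyphenyl)-3-methylbutan-1-one
Conditions: Dess–Martin periodinane, CH2Cl2, rt
Reagents that add atoms: none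
Why: Dess–Martin oxidation of a benzylic secondary alcohol to the ketone under neutral conditions; no stereocentre remains.

**Step 6**
Reactants: 10 1-(4-fluoro-2,6-dimethoxyphenyl)-3-methylbutan-1-one
Product: 11 1-(3-bromo-4-fluoro-2,6-dimethoxyphenyl)-3-methylbutan-1-one
Conditions: N-bromosuccinimide (1.0 equiv), MeCN, 0 °C to rt
Reagents that add atoms: N-bromosuccinimide, O=C1CCC(=O)N1Br
Why: Electrophilic aromatic bromination, in which the two free ring positions are equivalent by symmetry and each is ortho and para to a methoxy group, so one equivalent of reagent should give a single monobromide; no stereocentre is formed.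

**Step 7**
Reactants: 6 5-[(1R,2S)-1-hydroxy-3-methyl-2-[(4,4,5,5-tetramethyl-1,3,2-dioxaborolan-2-yl)methyl]butyl]-2,4,6-trimethoxybenzene-1,3-dicarbaldehyde; 11 1-(3-bromo-4-fluoro-2,6-dimethoxyphenyl)-3-methylbutan-1-one
Product: 13 5-[(2R,3S)-5,7-dimethoxy-6-(3-methylbutanoyl)-3-(propan-2-yl)-3,4-dihydro-2H-1-benzopyran-2-yl]-2,4,6-trimethoxybenzene-1,3-dicarbaldehyde, via fluoro alcohol 12 (not isolated)
Conditions: Pd(OAc)2 (5 mol %), 2-dicyclohexylphosphino-2',6'-diisopropoxybiphenyl (RuPhos, 10 mol %), K3PO4 (4 equiv), toluene–H2O (10:1), 80 °C; then DMSO added to the same flask, 100 °C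
Reagents that add atoms: none
Why: Zerovalent palladium inserts into the C–Br bond of 11, the primary alkyl boronate of 6 transmetalates with help from its own γ-alkoxide (a five-membered cyclic borate), and reductive elimination makes C4–C4a to give 12. The C2 alkoxide of 12 then adds to C8a, the Meisenheimer anion is stabilised by the para C6 carbonyl and the two meta methoxy groups, and loss of fluoride forms O1–C8a. The closest known reaction types are the hydroxyl-assisted B-alkyl Suzuki–Miyaura coupling and the intramolecular SNAr etherification of para-acyl fluoroarenes. The pyran ring closes in a 6-exo addition–elimination at an aromatic carbon. No stereocentre is formed: C2 keeps its configuration because its C–O bond is never broken and C3 is untouched, so the trans relation is carried over from 6. The step needs insertion into C–Br and not C–F, which the bond strengths secure, and ring closure at C8a only, which the six-membered tether and fluoride as the single leaving group secure; the mild phosphate base should leave most of the ketone un-enolised so that the para activation persists, and the formyl groups cannot enolise.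

**Step 8**
Reactants: 13 5-[(2R,3S)-5,7-dimethoxy-6-(3-methylbutanoyl)-3-(propan-2-yl)-3,4-dihydro-2H-1-benzopyran-2-yl]-2,4,6-trimethoxybenzene-1,3-dicarbaldehyde
Product: 14 5-[(2R,3S)-5,7-dihydroxy-6-(3-methylbutanoyl)-3-(propan-2-yl)-3,4-dihydro-2H-1-benzopyran-2-yl]-2,4,6-trihydroxybenzene-1,3-dicarbaldehyde (CNP0551232.1)
Conditions: BCl3 (excess), n-Bu4NI, CH2Cl2, −78 °C to 0 °C; then H2O
Reagents that add atoms: none
Why: Lewis-acid ether cleavage with iodide as the nucleophile, in which each of the five methoxy groups is ortho to a carbonyl group that anchors boron, iodide attacks only methyl carbon, and the secondary benzylic O1–C2 ether should survive because the boron-complexed formyl groups make the lower ring electron-poor; no stereocentre is touched.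

**Compound list**

1 | isoprene (2-methylbuta-1,3-diene) | C=CC(C)=C | starting material
2 | bis(pinacolato)diboron | CC1(C)OB(OC1(C)C)B1OC(C)(C)C(C)(C)O1 | starting material
3 | (Z)-2,2'-(2-methylbut-2-ene-1,4-diyl)bis(4,4,5,5-tetramethyl-1,3,2-dioxaborolane) | CC1(C)OB(C/C(C)=C\CB2OC(C)(C)C(C)(C)O2)OC1(C)C | intermediate
4 | 2,4,6-trimethoxybenzene-1,3,5-tricarbaldehyde | COc1c(C=O)c(OC)c(C=O)c(OC)c1C=O | starting material
5 | 5-[(1R,2S)-1-hydroxy-3-methyl-2-[(4,4,5,5-tetramethyl-1,3,2-dioxaborolan-2-yl)methyl]but-3-en-1-yl]-2,4,6-trimethoxybenzene-1,3-dicarbaldehyde | CC1(C)OB(C[C@@H](C(C)=C)[C@H](c2c(OC)c(C=O)c(OC)c(C=O)c2OC)O)OC1(C)C | intermediate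
6 | 5-[(1R,2S)-1-hydroxy-3-methyl-2-[(4,4,5,5-tetramethyl-1,3,2-dioxaborolan-2-yl)methyl]butyl]-2,4,6-trimethoxybenzene-1,3-dicarbaldehyde | CC1(C)OB(C[C@@H](C(C)C)[C@H](c2c(OC)c(C=O)c(OC)c(C=O)c2OC)O)OC1(C)C | intermediate
7 | 4-fluoro-2,6-dimethoxybenzaldehyde | COc1cc(F)cc(OC)c1C=O | starting material
8 | isobutylmagnesium bromide | CC(C)C[Mg]Br | starting material
9 | 1-(4-fluoro-2,6-dimethoxyphenyl)-3-methylbutan-1-ol (racemic) | COc1cc(F)cc(OC)c1C(O)CC(C)C | intermediate
10 | 1-(4-fluoro-2,6-dimethoxyphenyl)-3-methylbutan-1-one | COc1cc(F)cc(OC)c1C(=O)CC(C)C | intermediate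
11 | 1-(3-bromo-4-fluoro-2,6-dimethoxyphenyl)-3-methylbutan-1-one | COc1cc(F)c(Br)c(OC)c1C(=O)CC(C)C | intermediate
12 | 5-[(1R,2S)-2-{[6-fluoro-2,4-dimethoxy-3-(3-methylbutanoyl)phenyl]methyl}-1-hydroxy-3-methylbutyl]-2,4,6-trimethoxybenzene-1,3-dicarbaldehyde | COc1cc(F)c(C[C@@H](C(C)C)[C@H](c2c(OC)c(C=O)c(OC)c(C=O)c2OC)O)c(OC)c1C(=O)CC(C)C | intermediate (not isolated)
13 | 5-[(2R,3S)-5,7-dimethoxy-6-(3-methylbutanoyl)-3-(propan-2-yl)-3,4-dihydro-2H-1-benzopyran-2-yl]-2,4,6-trimethoxybenzene-1,3-dicarbaldehyde | CC(C)CC(=O)c1c(OC)cc2c(c1OC)C[C@@H](C(C)C)[C@H](c1c(OC)c(C=O)c(OC)c(C=O)c1OC)O2 | intermediate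
14 | 5-[(2R,3S)-5,7-dihydroxy-6-(3-methylbutanoyl)-3-(propan-2-yl)-3,4-dihydro-2H-1-benzopyran-2-yl]-2,4,6-trihydroxybenzene-1,3-dicarbaldehyde | CC(C)CC(=O)c1c(O)cc2c(c1O)C[C@@H](C(C)C)[C@H](c1c(O)c(C=O)c(O)c(C=O)c1O)O2 | target

**Step count and risks**

Total steps: 8. Longest linear sequence: 5 steps (steps 1, 2, 3, 7, 8; the ring A arm, steps 4, 5, 6, 7, 8, is equally long).

The three steps most likely to fail:

1. Step 7. Transmetalation of the β-branched alkyl boronate onto a di-ortho-substituted aryl-palladium species may be slow, so that protodeboronation competes. The ring closure may also stall if the C6 ketone enolises (loss of the para activation) or condenses with a formyl group of a second molecule in hot DMSO. The fallback sets out from 6 and comes back at 13, and replaces the SNAr closure by a palladium-catalysed C–O coupling of an aryl bromide. Commercial 4-bromo-2,6-dimethoxybenzaldehyde F1 would be treated with 8 to give racemic 1-(4-bromo-2,6-dimethoxyphenyl)-3-methylbutan-1-ol F2. Dess–Martin oxidation should give 1-(4-bromo-2,6-dimethoxyphenyl)-3-methylbutan-1-one F3, and iodination with N-iodosuccinimide and catalytic CF3CO2H in MeCN should give 1-(4-bromo-3-iodo-2,6-dimethoxyphenyl)-3-methylbutan-1-one F4. B-alkyl Suzuki–Miyaura coupling of 6 at the C–I bond (PdCl2(dppf), K3PO4, DMF–H2O, 50 °C) should give 5-[(1R,2S)-2-{[6-bromo-2,4-dimethoxy-3-(3-methylbutanoyl)phenyl]methyl}-1-hydroxy-3-methylbutyl]-2,4,6-trimethoxybenzene-1,3-dicarbaldehyde F5. An intramolecular palladium-catalysed etherification (Pd(OAc)2, 2-(di-tert-butylphosphino)-1,1'-binaphthyl, Cs2CO3, toluene, 80 °C) needs no activation by the ketone, runs in a non-polar medium, and would close O1–C8a with retention at C2 to give 13.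

2. Step 2. The catalyst may discriminate poorly between the faces of a formyl group flanked by two methoxy groups, and a second allyl transfer to the same arene may occur. The fallback sets out from 3 and 4 and comes back at 5. The uncatalysed allylboration (toluene, 40 °C) runs through the same closed transition state, so it should give the syn adduct reliably, as the racemate of 5 and its enantiomer 5-[(1S,2R)-1-hydroxy-3-methyl-2-[(4,4,5,5-tetramethyl-1,3,2-dioxaborolan-2-yl)methyl]but-3-en-1-yl]-2,4,6-trimethoxybenzene-1,3-dicarbaldehyde F6. The two would be separated by preparative chromatography on a chiral stationary phase, and 5 continues at step 3.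

3. Step 8. Cleavage may stop once the carbonyl anchors are saturated, or the Lewis acid may ionise the benzylic C2–O1 bond. The fallback sets out from 13 and comes back at 14 and changes the mechanism to nucleophilic demethylation under basic conditions: lithium 4-methylbenzenethiolate in HMPA–toluene at 110 °C attacks the methyl carbons by SN2 and cannot ionise the benzylic ether. No new compound is made on the way.

**Further compounds**

F1 | step 7 | 4-bromo-2,6-dimethoxybenzaldehyde (bought, first compound of the fallback) | COc1cc(Br)cc(OC)c1C=O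
F2 | step 7 | 1-(4-bromo-2,6-dimethoxyphenyl)-3-methylbutan-1-ol (racemic) | COc1cc(Br)cc(OC)c1C(O)CC(C)C
F3 | step 7 | 1-(4-bromo-2,6-dimethoxyphenyl)-3-methylbutan-1-one | COc1cc(Br)cc(OC)c1C(=O)CC(C)C
F4 | step 7 | 1-(4-bromo-3-iodo-2,6-dimethoxyphenyl)-3-methylbutan-1-one | COc1cc(Br)c(I)c(OC)c1C(=O)CC(C)C
F5 | step 7 | 5-[(1R,2S)-2-{[6-bromo-2,4-dimethoxy-3-(3-methylbutanoyl)phenyl]methyl}-1-hydroxy-3-methylbutyl]-2,4,6-trimethoxybenzene-1,3-dicarbaldehyde | COc1cc(Br)c(C[C@@H](C(C)C)[C@H](c2c(OC)c(C=O)c(OC)c(C=O)c2OC)O)c(OC)c1C(=O)CC(C)C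
F6 | step 2 | 5-[(1S,2R)-1-hydroxy-3-methyl-2-[(4,4,5,5-tetramethyl-1,3,2-dioxaborolan-2-yl)methyl]but-3-en-1-yl]-2,4,6-trimethoxybenzene-1,3-dicarbaldehyde | CC1(C)OB(C[C@H](C(C)=C)[C@@H](c2c(OC)c(C=O)c(OC)c(C=O)c2OC)O)OC1(C)C
F0 | step 8 | none | none
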